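On this bench the pitfall is to count J lost as Q: in delta J reads 0% at 60.0 min, yet Q reads 32%, down from 34% at 30.0 min.

| flask | J | G | E | D | temperature | remark | time |
|---|---|---|---|---|---|---|---|
| zeta | 20 mM | 20 mM | 11 mM | 2 mM | 25 °C | run made earlier |  |
| gamma | 20 mM | 20 mM | 41 mM | 2 mM | 58 °C | run made earlier |  |
| delta | 20 mM | 20 mM | 40 mM | 2.5 mM | 25 °C | run made earlier |  |
| noon | 20 mM | 20 mM | 25.0 mM | 2.00 mM | 10 °C |  | 20 min |
| dawn | 20 mM | 20 mM | 60.0 mM | 1.00 mM | 35 °C |  | 20 min |
| spring | 20 mM | 20 mM | 40.0 mM | 2.00 mM | 50 °C |  | 20 min |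
| dusk | 20 mM | 20 mM | 40.0 mM | 2.00 mM | 35 °C |  | 20 min |
| midnight | 20 mM | 20 mM | 25.0 mM | 3.00 mM | 70 °C |  | 20 min |
| winter | 20 mM | 20 mM | 12.0 mM | 4.00 mM | 35 °C |  | 20 min |

| run | time / min | Q / % | J / % |
|---|---|---|---|
| zeta | 5.00 | 8 | 43 |
| zeta | 15.0 | 11 | 37 |
| zeta | 30.0 | 14 | 32 |
| zeta | 60.0 | 13 | 29 |
| gamma | 2.50 | 27 | 13 |
| gamma | 8.00 | 37 | 4 |
| gamma | 12.0 | 38 | 1 |
| gamma | 20.0 | 39 | 0 |
| delta | 5.00 | 20 | 26 |
| delta | 15.0 | 30 | 13 |
| delta | 30.0 | 34 | 4 |
| delta | 60.0 | 32 | 0 |

(readings scatter by 1.5 percentage points)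

* the flasks by amount of Q, in percent of the J and G together charged, highest first, at 20 min (noon / dawn / spring / dusk / midnight / winter)
* the amount of Q, in percent of the J and G together charged of the flask you put first, at 20 min
* the amount of Q, in percent of the J and G together charged of the flask you put last, at 20 min

For whoever takes over, here is how we reckon: follow one molecule of E. We assume that D takes E first, one for one, and that each remaining E converts one J or G. Q and its mirror image then interchange, so a converted molecule stands as Q with a chance of one half. Where E is the limiting reagent, this gives the Q ceiling, our name for the Q that the charge pays for: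

ceiling = 0.5 · (c_E − c_D) / (c_J + c_G)

zeta: 11.2%

winter: 10.0%

midnight: 27.5%

Zeta reads 13% at 60.0 min. Without D the ceiling would be 13.7%, so a scatter of 1.5 percentage points does not separate the two, and we commit to the lower value as our own assumption.

When you come, expect Q near 10.0% in winter and near 27.5% in midnight. Do not leave winter longer in the hope of more Q: time does not enter the ceiling. Noon is cold and we expect it below its ceiling, but we place it above winter: zeta already reads 11% at 15.0 min, with less E than noon, though warmer. For the hot flasks with E to spare, gamma's 39% at 20.0 min is our guide.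

The forecast gives spring > dawn > dusk > midnight > winter > noon, with 37% (34% to 41%) first and 16% (11% to 20%) last, and says “Winter is E-limited”.

The flasks give spring > dawn > dusk > midnight > noon > winter, with spring at 38.2% and winter last at 9.93%, against a ceiling of 10.0%.

    E + J → Q (k = 0.273 /M/s, Ea = 46.0 kJ/mol)
    E + D → L (k = 6.16 /M/s, Ea = 36.0 kJ/mol)
    Q ⇌ Z (k = 0.00834 /s, Ea = 90.0 kJ/mol)
    E + G → Z (k = 0.0499 /M/s, Ea = 64.0 kJ/mol)
    (constants at 50 °C)

Here Z is the mirror image of Q, and L is what E makes with D. Left until 200 min, winter holds 10.0% of Q, which is no real change. Midnight has a ceiling of 27.5% and gives 27.5% at 20.0 min, with 0.0205% of its E left.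

(The readings stem from a simulated flask on assumed constants; the scatter is artificial.)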